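**Plan**

1. Numbering (halimane): ring A = C1, C2, C3, C4, C5, C10; ring B = C5 to C10; C11–C16 chain on C9; C17 on C8; C18 (CO2Me) and C19 (CH3) on C4; C20 on C9. α is the face of H-5 in the target; all bicyclic intermediates carry 4α-CO2Me, 8α-CH3, 9α-CH3 and the C11 carbon on C9β.
2. Cuts, in retrosynthetic order: the two acetates; the C13 oxygen (epoxide opening); the C12–C13 bond (sp3–sp2 coupling); then C9–C10 and C7–C8 together, a [4+2] between the ring A diene C10=C5–C6=C7 and an (E)-2-methylbut-2-enoyl unit (C8=C9, C11 as carbonyl).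
3. Enabling feature: C1 of ring A and C11 on C9 both sit one bond from the new C9–C10 bond, so a three-atom ester tether C1–O–C11(=O) (a temporary γ-lactone) can hold the dienophile over the diene; the C1=C10 alkene of the target marks where that oxygen was.
4. Forward: ring A from a cyclohexanone β-keto ester; dienyl tiglate; intramolecular Diels–Alder closes ring B and the lactone; lactone opened to the C11=C12 vinyl group; C1 ketone, enone, reductive 1,3-transposition to the C1=C10 alkene; side chain by B-alkyl coupling, epoxidation, hydrolysis, acetylation.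
5. Stereochemistry: C4 by auxiliary-controlled methylation; the C1 carbinol (CBS) passes its configuration through the tether to C9 and C8 (with the (E)-dienophile geometry); a second C1 carbinol (CBS) passes it to C5 by suprafacial diazene hydrogen transfer; C13 and C14 by asymmetric epoxidation and invertive opening at C13.

Key step: step 9

Assumption: in step 2 the toluene/HMPA ligand set is taken to give the R ester; if the sense proves opposite, tert-butyl D-valinate serves with the same chemistry.

**Route**

Step 1
Reactants: 1 methyl 2-oxocyclohexane-1-carboxylate; 2 tert-butyl L-valinate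
Product: 3 methyl 2-{[(2S)-1-tert-butoxy-3-methyl-1-oxobutan-2-yl]amino}cyclohex-1-ene-1-carboxylate
Conditions: TsOH (cat.), toluene, reflux, Dean–Stark trap
Reagents that add atoms: none
Why: Condensation of the β-keto ester with the primary amine should give the hydrogen-bonded enamino ester, with water removed azeotropically.

Step 2
Reactants: 3 enamino ester
Product: 5 methyl (R)-1-methyl-2-oxocyclohexane-1-carboxylate, via C-methylated imine 4 (not isolated)
Conditions: LiN(iPr)2, toluene, HMPA, −78 °C; MeI, −78 → −20 °C; then 1 M aq. HCl, 23 °C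
Reagents that add atoms: iodomethane, CI; water, O
Why: Diastereoselective C-alkylation of the chelated lithio-enamine, in which the valine ester shields one face, should set the quaternary C4, and acid hydrolysis of the imine returns the ketone and the auxiliary.

Step 3
Reactants: 5 (R)-keto ester
Product: 6 methyl (R)-1-methyl-2-oxocyclohex-3-ene-1-carboxylate
Conditions: Pd(OCOCF3)2 (5 mol %), DMSO (10 mol %), O2 (1 atm), AcOH, 80 °C
Reagents that add atoms: none
Why: Palladium-catalysed aerobic dehydrogenation (Saegusa-type, via the palladium enolate and β-hydride elimination) can only run toward C10/C1 because C4 is quaternary, which also rules out aromatisation.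

Step 4
Reactants: 6 enone ester
Product: 7 methyl (1R)-2-ethynyl-2-hydroxy-1-methylcyclohex-3-ene-1-carboxylate (both C2 epimers)
Conditions: HC≡CMgBr, THF, −78 → 0 °C; aq. NH4Cl
Reagents that add atoms: ethynylmagnesium bromide, C#C[Mg]Br
Why: 1,2-Grignard addition of the small alkynyl nucleophile to the enone carbonyl should outpace attack on the α-quaternary ester, and the new carbinol centre is erased in step 5.

Step 5
Reactants: 7 tertiary alcohol
Product: 8 methyl (R)-2-ethynyl-1-methyl-4-oxocyclohex-2-ene-1-carboxylate
Conditions: pyridinium chlorochromate [C5H5NH][CrO3Cl], 4 Å molecular sieves, CH2Cl2, 23 °C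
Reagents that add atoms: none
Why: Babler–Dauben oxidative transposition: the tertiary chromate ester shifts [3,3] across the ring alkene (the alkyne cannot take part) and the secondary chromate is oxidised to the 3-ethynyl enone with its carbonyl at C1.

Step 6
Reactants: 8 enynone
Product: 9 methyl (1R,4R)-2-ethynyl-4-hydroxy-1-methylcyclohex-2-ene-1-carboxylate
Conditions: (S)-2-methyl-CBS-oxazaborolidine (20 mol %), catecholborane, toluene, −78 °C
Reagents that add atoms: none
Why: Corey–Bakshi–Shibata reduction with the alkenyl branch as the large group should deliver hydride under catalyst control to give the 1β (R) carbinol, and catecholborane at −78 °C does not hydroborate the alkyne.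

Step 7
Reactants: 9 enynol
Product: 10 methyl (1R,4R)-2-ethenyl-4-hydroxy-1-methylcyclohex-2-ene-1-carboxylate
Conditions: H2 (1 atm), Pd/CaCO3 poisoned with Pb(OAc)2 (Lindlar catalyst), quinoline, EtOAc, 23 °C
Reagents that add atoms: none
Why: Lindlar semi-hydrogenation should stop at the vinyl stage for the terminal alkyne and leave the trisubstituted ring alkene alone, giving the 1-vinylcyclohexene diene.

Step 8
Reactants: 10 dienol; 11 tiglic acid, (E)-2-methylbut-2-enoic acid
Product: 12 methyl (1R,4R)-2-ethenyl-1-methyl-4-{[(E)-2-methylbut-2-enoyl]oxy}cyclohex-2-ene-1-carboxylate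
Conditions: DCC, DMAP (cat.), CH2Cl2, 0 → 23 °C
Reagents that add atoms: none
Why: Steglich esterification should acylate the secondary allylic alcohol with retention at C1 and without change of the (E)-geometry of the acid.

Step 9
Reactants: 12 dienyl tiglate
Product: 13 methyl 11-oxo-1β,11-epoxy-12,13,14,15,16-pentanorhalim-5-en-18-oate (10α-H; γ-lactone C1β–O–C11(=O)–C9β)
Conditions: BHT (cat.), 1,2-dichlorobenzene (0.01 M), 180 °C, sealed tube
Reagents that add atoms: none
Why: Thermal intramolecular Diels–Alder reaction: the C10=C5–C6=C7 diene of ring A, held s-cis by the quaternary C4, adds suprafacially to the C8=C9 bond of the tiglate and forms C9–C10 and C7–C8 in one concerted [4+2] step. The closest known reaction type is the ester-tethered intramolecular Diels–Alder reaction of 3-acyloxy-1-vinylcyclohexenes bearing unsaturated acyl groups, which gives the same peri-fused γ-lactone skeleton. Ring B closes as the six-membered cycloaddition ring, and the lactone closes as a five-membered ring in which the three-atom tether C1–O–C11 joins diene terminus C10 to C9, which forces the C11 carbonyl endo, over ring A. The 1β-oxygen can reach only the β-face of the diene, so C10 takes C9 from that face (10α-H) and C11 ends β on C9 with C20 α, while the (E)-geometry of the dienophile fixes C17 cis to C20 (8α-CH3); no regiochemical or exo alternative is geometrically open. The selectivity needed is cycloaddition faster than [1,5]-hydrogen shift in the diene or ester elimination, which high dilution, a radical inhibitor and the entropic advantage of the tether should secure.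

Step 10
Reactants: 13 lactone
Product: 14 methyl 11-hydroxy-1β,11-epoxy-12,13,14,15,16-pentanorhalim-5-en-18-oate (10α-H; lactol, both C11 anomers)
Conditions: i-Bu2AlH (1.05 equiv), toluene, −78 °C; aq. Rochelle salt (KNaC4H4O6)
Reagents that add atoms: none
Why: Partial hydride reduction of the strained γ-lactone to the lactol (stable tetrahedral aluminate at −78 °C) should be faster than attack on the neopentyl-type C18 methyl ester when one equivalent is used.

Step 11
Reactants: 14 lactol
Product: 16 methyl 1β-hydroxy-13,14,15,16-tetranorhalima-5,11-dien-18-oate (10α-H), via open hydroxy aldehyde 15 (not isolated)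
Conditions: Ph3PCH3Br, KOtBu, THF, 0 → 65 °C
Reagents that add atoms: methyltriphenylphosphonium bromide, C[P+](c1ccccc1)(c1ccccc1)c1ccccc1.[Br-]
Why: Wittig methylenation of the aldehyde tautomer of the lactol, which has no α-hydrogen and so cannot epimerise, should install C12 and release the 1β-hydroxyl.

Step 12
Reactants: 16 hydroxy diene
Product: 18 methyl 1-oxo-13,14,15,16-tetranorhalima-5(10),11-dien-18-oate, via β,γ-unsaturated ketone 17 (not isolated)
Conditions: Dess–Martin periodinane, NaHCO3, CH2Cl2, 23 °C; then DBU, 23 °C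
Reagents that add atoms: none
Why: Dess–Martin oxidation gives the C1 ketone, and base-mediated isomerisation through the dienolate should move the C5=C6 alkene into conjugation as the tetrasubstituted C5=C10 enone, erasing the C10 centre.

Step 13
Reactants: 18 enone
Product: 19 methyl (1R)-1β-hydroxy-13,14,15,16-tetranorhalima-5(10),11-dien-18-oate
Conditions: (S)-2-methyl-CBS-oxazaborolidine (0.5 equiv), catecholborane, toluene, −78 → −40 °C
Reagents that add atoms: none
Why: Corey–Bakshi–Shibata reduction under catalyst control, with the tetrasubstituted alkenyl branch as the large group, should give the 1β (R) allylic alcohol, and the vinyl group is inert to catecholborane at low temperature.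

Step 14
Reactants: 19 allylic alcohol
Product: 22 methyl 13,14,15,16-tetranorhalima-1(10),11-dien-18-oate (5α-H), via allylic sulfonylhydrazine 20 (not isolated), via allylic diazene 21 (not isolated)
Conditions: PPh3, DEAD, 2-nitrobenzenesulfonylhydrazide, N-methylmorpholine, −30 °C; then 23 °C
Reagents that add atoms: none
Why: Mitsunobu displacement with inversion places the hydrazine nitrogen on the α-face of C1, sulfinate loss gives the monoalkyl diazene, and its retro-ene loss of N2 should deliver hydrogen suprafacially to C5 (5α-H) while the alkene moves to C1=C10 (reductive 1,3-transposition).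

Step 15
Reactants: 23 ethyl acetoacetate
Product: 24 ethyl (E)-3-{[(trifluoromethyl)sulfonyl]oxy}but-2-enoate
Conditions: aq. Me4NOH, hexanes, 5 °C; (CF3SO2)2O
Reagents that add atoms: trifluoromethanesulfonic anhydride, O=S(=O)(OS(=O)(=O)C(F)(F)F)C(F)(F)F
Why: O-Sulfonylation of the non-chelated tetraalkylammonium enolate, which prefers the extended geometry, should give the (E)-enol triflate.

Step 16
Reactants: 24 enol triflate ester
Product: 25 (E)-4-hydroxybut-2-en-2-yl trifluoromethanesulfonate
Conditions: i-Bu2AlH (2.2 equiv), CH2Cl2, −78 °C; aq. Rochelle salt (KNaC4H4O6)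
Reagents that add atoms: none
Why: Low-temperature hydride reduction should convert the conjugated ester into the allylic alcohol without touching the alkenyl triflate or the alkene geometry.

Step 17
Reactants: 22 diene ester; 25 hydroxy alkenyl triflate
Product: 27 methyl (13E)-15-hydroxyhalima-1(10),13-dien-18-oate, via B-alkylborane 26 (not isolated)
Conditions: 9-BBN dimer, THF, 23 °C; then 25, PdCl2(dppf) (5 mol %), AsPh3, aq. K3PO4, DMF, 23 → 50 °C
Reagents that add atoms: none
Why: Anti-Markovnikov hydroboration is selective for the monosubstituted vinyl group over the hindered trisubstituted ring alkene, and B-alkyl Suzuki–Miyaura coupling with the alkenyl triflate should form C12–C13 with retention of the (E)-geometry.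

Step 18
Reactants: 27 (E)-allylic alcohol
Product: 28 methyl (13R,14R)-13,14-epoxy-15-hydroxyhalim-1(10)-en-18-oate
Conditions: Ti(OiPr)4 (10 mol %), D-(−)-diethyl tartrate (12 mol %), t-BuOOH, 4 Å molecular sieves, CH2Cl2, −20 °C
Reagents that add atoms: tert-butyl hydroperoxide, CC(C)(C)OO
Why: Sharpless asymmetric epoxidation is directed by the allylic hydroxyl, so the ring alkene is not touched, and the D-tartrate ligand should deliver oxygen to the face that gives the (13R,14R)-epoxide, as with other (E)-3-methylalk-2-en-1-ols.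

Step 19
Reactants: 28 epoxy alcohol
Product: 29 methyl (13S,14R)-13,14,15-trihydroxyhalim-1(10)-en-18-oate
Conditions: HClO4 (0.05 M), THF/H2O (3:1), 0 → 23 °C
Reagents that add atoms: water, O
Why: In acid-catalysed epoxide hydrolysis water should attack the tertiary carbon C13 with inversion (borderline SN2), turning the (13R,14R)-epoxide into the (13S,14R)-triol.

Step 20
Reactants: 29 triol
Product: 30 methyl (4R,5R,8R,9S,13S,14R)-14,15-diacetoxy-13-hydroxyhalim-1(10)-en-18-oate
Conditions: Ac2O, pyridine, CH2Cl2, 0 → 23 °C
Reagents that add atoms: acetic anhydride, CC(=O)OC(C)=O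
Why: Acetylation without a nucleophilic catalyst should esterify the primary C15 and secondary C14 hydroxyls and leave the hindered tertiary C13 hydroxyl free.

**Compound list**

1 | methyl 2-oxocyclohexane-1-carboxylate | COC(=O)C1CCCCC1=O | starting material
2 | tert-butyl L-valinate | CC(C)[C@H](N)C(=O)OC(C)(C)C | starting material
3 | methyl 2-{[(2S)-1-tert-butoxy-3-methyl-1-oxobutan-2-yl]amino}cyclohex-1-ene-1-carboxylate | COC(=O)C1=C(N[C@@H](C(C)C)C(=O)OC(C)(C)C)CCCC1 | intermediate
4 | methyl (1R)-2-{[(2S)-1-tert-butoxy-3-methyl-1-oxobutan-2-yl]imino}-1-methylcyclohexane-1-carboxylate | COC(=O)[C@]1(C)CCCCC1=N[C@@H](C(C)C)C(=O)OC(C)(C)C | intermediate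
5 | methyl (R)-1-methyl-2-oxocyclohexane-1-carboxylate | COC(=O)[C@]1(C)CCCCC1=O | intermediate
6 | methyl (R)-1-methyl-2-oxocyclohex-3-ene-1-carboxylate | COC(=O)[C@]1(C)CCC=CC1=O | intermediate
7 | methyl (1R)-2-ethynyl-2-hydroxy-1-methylcyclohex-3-ene-1-carboxylate (C2 epimers) | COC(=O)[C@]1(C)CCC=CC1(O)C#C | intermediate
8 | methyl (R)-2-ethynyl-1-methyl-4-oxocyclohex-2-ene-1-carboxylate | COC(=O)[C@]1(C)CCC(=O)C=C1C#C | intermediate
9 | methyl (1R,4R)-2-ethynyl-4-hydroxy-1-methylcyclohex-2-ene-1-carboxylate | COC(=O)[C@]1(C)CC[C@@H](O)C=C1C#C | intermediate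
10 | methyl (1R,4R)-2-ethenyl-4-hydroxy-1-methylcyclohex-2-ene-1-carboxylate | COC(=O)[C@]1(C)CC[C@@H](O)C=C1C=C | intermediate
11 | tiglic acid, (E)-2-methylbut-2-enoic acid | C/C=C(\C)C(=O)O | starting material
12 | methyl (1R,4R)-2-ethenyl-1-methyl-4-{[(E)-2-methylbut-2-enoyl]oxy}cyclohex-2-ene-1-carboxylate | COC(=O)[C@]1(C)CC[C@@H](OC(=O)/C(C)=C/C)C=C1C=C | intermediate
13 | methyl 11-oxo-1β,11-epoxy-12,13,14,15,16-pentanorhalim-5-en-18-oate (10α-H; tricyclic γ-lactone) | COC(=O)[C@]1(C)CC[C@H]2OC(=O)[C@@]3(C)[C@H](C)CC=C1[C@@H]23 | intermediate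
14 | methyl 11-hydroxy-1β,11-epoxy-12,13,14,15,16-pentanorhalim-5-en-18-oate (10α-H; lactol, C11 anomers) | COC(=O)[C@]1(C)CC[C@H]2OC(O)[C@@]3(C)[C@H](C)CC=C1[C@@H]23 | intermediate
15 | methyl 1β-hydroxy-11-oxo-12,13,14,15,16-pentanorhalim-5-en-18-oate (10α-H; open hydroxy aldehyde) | COC(=O)[C@]1(C)CC[C@@H](O)[C@@H]2C1=CC[C@@H](C)[C@]2(C)C=O | intermediate
16 | methyl 1β-hydroxy-13,14,15,16-tetranorhalima-5,11-dien-18-oate (10α-H) | COC(=O)[C@]1(C)CC[C@@H](O)[C@@H]2C1=CC[C@@H](C)[C@]2(C)C=C | intermediate
17 | methyl 1-oxo-13,14,15,16-tetranorhalima-5,11-dien-18-oate (10α-H) | COC(=O)[C@]1(C)CCC(=O)[C@@H]2C1=CC[C@@H](C)[C@]2(C)C=C | intermediate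
18 | methyl 1-oxo-13,14,15,16-tetranorhalima-5(10),11-dien-18-oate | COC(=O)[C@]1(C)CCC(=O)C2=C1CC[C@@H](C)[C@]2(C)C=C | intermediate
19 | methyl (1R)-1β-hydroxy-13,14,15,16-tetranorhalima-5(10),11-dien-18-oate | COC(=O)[C@]1(C)CC[C@@H](O)C2=C1CC[C@@H](C)[C@]2(C)C=C | intermediate
20 | methyl 1α-[1-(2-nitrobenzenesulfonyl)hydrazinyl]-13,14,15,16-tetranorhalima-5(10),11-dien-18-oate | COC(=O)[C@]1(C)CC[C@H](N(N)S(=O)(=O)c3ccccc3[N+](=O)[O-])C2=C1CC[C@@H](C)[C@]2(C)C=C | intermediate
21 | methyl 1α-diazenyl-13,14,15,16-tetranorhalima-5(10),11-dien-18-oate | COC(=O)[C@]1(C)CC[C@H](N=N)C2=C1CC[C@@H](C)[C@]2(C)C=C | intermediate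
22 | methyl (4R,5R,8R,9S)-13,14,15,16-tetranorhalima-1(10),11-dien-18-oate (5α-H) | COC(=O)[C@]1(C)CCC=C2[C@H]1CC[C@@H](C)[C@]2(C)C=C | intermediate
23 | ethyl acetoacetate | CCOC(=O)CC(C)=O | starting material
24 | ethyl (E)-3-{[(trifluoromethyl)sulfonyl]oxy}but-2-enoate | CCOC(=O)/C=C(\C)OS(=O)(=O)C(F)(F)F | intermediate
25 | (E)-4-hydroxybut-2-en-2-yl trifluoromethanesulfonate | OC/C=C(\C)OS(=O)(=O)C(F)(F)F | intermediate
26 | methyl 12-(9-borabicyclo[3.3.1]nonan-9-yl)-13,14,15,16-tetranorhalim-1(10)-en-18-oate | COC(=O)[C@]1(C)CCC=C2[C@H]1CC[C@@H](C)[C@]2(C)CCB3C4CCCC3CCC4 | intermediate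
27 | methyl (4R,5R,8R,9S,13E)-15-hydroxyhalima-1(10),13-dien-18-oate | COC(=O)[C@]1(C)CCC=C2[C@H]1CC[C@@H](C)[C@]2(C)CC/C(C)=C/CO | intermediate
28 | methyl (4R,5R,8R,9S,13R,14R)-13,14-epoxy-15-hydroxyhalim-1(10)-en-18-oate | COC(=O)[C@]1(C)CCC=C2[C@H]1CC[C@@H](C)[C@]2(C)CC[C@@]3(C)O[C@@H]3CO | intermediate
29 | methyl (4R,5R,8R,9S,13S,14R)-13,14,15-trihydroxyhalim-1(10)-en-18-oate | COC(=O)[C@]1(C)CCC=C2[C@H]1CC[C@@H](C)[C@]2(C)CC[C@](C)(O)[C@@H](CO)O | intermediate
30 | methyl (4R,5R,8R,9S,13S,14R)-14,15-diacetoxy-13-hydroxyhalim-1(10)-en-18-oate | COC(=O)[C@]1(C)CCC=C2[C@H]1CC[C@@H](C)[C@]2(C)CC[C@](C)(O)[C@@H](COC(C)=O)OC(C)=O | target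

**Step count and risks**

Total steps: 20. Longest linear sequence: 18 (steps 1–14 and 17–20); steps 15–16 prepare the coupling partner 25.

Most likely to fail:

Step 9. The cycloaddition of the weakly activated, trisubstituted dienophile may be too slow, so that [1,5]-hydrogen migration within the diene or thermal loss of the acyloxy group takes over. The fallback is an intermolecular, catalyst-controlled [4+2] that sets out from dienol 10. Silylation (TBSCl, imidazole, DMF) would give methyl (1R,4R)-4-[(tert-butyldimethylsilyl)oxy]-2-ethenyl-1-methylcyclohex-2-ene-1-carboxylate F1. Diels–Alder reaction of F1 with (E)-2-methylbut-2-enal under a chiral oxazaborolidinium triflimide Lewis acid (CH2Cl2, −78 → −40 °C) should give the ortho adduct methyl 1β-[(tert-butyldimethylsilyl)oxy]-11-oxo-12,13,14,15,16-pentanorhalim-5-en-18-oate F2. The catalyst enantiomer is chosen to expose the enal face that leads to 8R,9S; C8 and C9 depend only on that face, so F2 is a mixture at C10 alone. Wittig methylenation (Ph3PCH3Br, KOtBu) would give methyl 1β-[(tert-butyldimethylsilyl)oxy]-13,14,15,16-tetranorhalima-5,11-dien-18-oate F3, and Bu4NF would give methyl 1β-hydroxy-13,14,15,16-tetranorhalima-5,11-dien-18-oate (C10 epimers) F4. Dess–Martin oxidation and DBU then merge both C10 epimers into enone 18, where the route is rejoined.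

Step 10. The hydride may not distinguish cleanly between the lactone and the C18 methyl ester, or the lactol may be over-reduced to the diol. The fallback is aminolysis followed by an amide-selective reduction, setting out from lactone 13. MeNH(OMe)·HCl and AlMe3 (CH2Cl2, 0 → 23 °C) should open the strained lactone to methyl 1β-hydroxy-11-[methoxy(methyl)amino]-11-oxo-12,13,14,15,16-pentanorhalim-5-en-18-oate F5. Cp2Zr(H)Cl (THF, 23 °C) reduces tertiary amides to aldehydes and leaves esters alone, giving aldehyde 15, which closes to lactol 14, where the route is rejoined.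

Step 14. The SN2 displacement at the hindered allylic C1 may be slow, so that ionisation and elimination to dienes compete. The fallback is palladium-catalysed formate hydrogenolysis, setting out from alcohol 19. ClCO2Me and pyridine would give methyl 1β-[(methoxycarbonyl)oxy]-13,14,15,16-tetranorhalima-5(10),11-dien-18-oate F6. With Pd(OAc)2, PBu3 and HCO2NH4 in dioxane at 80 °C, zerovalent palladium should ionise the carbonate with inversion (metal on the α-face), and the formate-derived hydride is passed from the metal to the more substituted terminus C5. This again gives the 5α-H C1=C10 alkene 22, where the route is rejoined.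

Further compounds
F1 | step 9 | methyl (1R,4R)-4-[(tert-butyldimethylsilyl)oxy]-2-ethenyl-1-methylcyclohex-2-ene-1-carboxylate | COC(=O)[C@]1(C)CC[C@@H](O[Si](C)(C)C(C)(C)C)C=C1C=C
F2 | step 9 | methyl 1β-[(tert-butyldimethylsilyl)oxy]-11-oxo-12,13,14,15,16-pentanorhalim-5-en-18-oate (C10 epimers) | COC(=O)[C@]1(C)CC[C@@H](O[Si](C)(C)C(C)(C)C)C2C1=CC[C@@H](C)[C@]2(C)C=O
F3 | step 9 | methyl 1β-[(tert-butyldimethylsilyl)oxy]-13,14,15,16-tetranorhalima-5,11-dien-18-oate (C10 epimers) | COC(=O)[C@]1(C)CC[C@@H](O[Si](C)(C)C(C)(C)C)C2C1=CC[C@@H](C)[C@]2(C)C=C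
F4 | step 9 | methyl 1β-hydroxy-13,14,15,16-tetranorhalima-5,11-dien-18-oate (C10 epimers) | COC(=O)[C@]1(C)CC[C@@H](O)C2C1=CC[C@@H](C)[C@]2(C)C=C
F5 | step 10 | methyl 1β-hydroxy-11-[methoxy(methyl)amino]-11-oxo-12,13,14,15,16-pentanorhalim-5-en-18-oate (10α-H) | COC(=O)[C@]1(C)CC[C@@H](O)[C@@H]2C1=CC[C@@H](C)[C@]2(C)C(=O)N(C)OC
F6 | step 14 | methyl 1β-[(methoxycarbonyl)oxy]-13,14,15,16-tetranorhalima-5(10),11-dien-18-oate | COC(=O)[C@]1(C)CC[C@@H](OC(=O)OC)C2=C1CC[C@@H](C)[C@]2(C)C=C
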